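**Strategy.** Everything rests on disconnecting the bond between the two adjacent spiro carbons of the cyclopentane: the carbon flanked by both ring carbonyls of the six-membered trione ring and C2 of the pinane. The trione ring is carried as a cheap, flat phloroglucinol-type arene (2,6-dihydroxy-4-methoxy-3,5-dimethylphenyl). A Pd(0) allylic alkylation through the phenol ipso carbon dearomatises this ring, closes the five-membered ring and creates both quaternary carbons in one operation. The precursor is a tertiary allylic carbonate of a pin-3-ene carrying the arene on a three-carbon tether. The step exploits the 1,3-dioxygenated ring carbon as a latent phenoxide and the double inversion of Pd allyl chemistry, which delivers carbon to the hindered gem-dimethyl-bridge face of pinane C2.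

Key step: step 10

Assumption: (1R,5R)-(+)-β-pinene is taken as a purchasable terpene, and 18 is drawn as one of its two equivalent, interconverting enol tautomers.

**Step 1**
Reactants: 1 1-(2,4,6-trihydroxyphenyl)ethanone
Product: 2 1-(2,4,6-trihydroxy-3,5-dimethylphenyl)ethanone
Conditions: MeI (2.1 equiv), NaOMe, MeOH, 0 °C to rt
Reagents that add atoms: iodomethane CI
Why: C-alkylation of the ambident phloroglucinolate at its two free ring carbons in a protic medium, the acyl group letting the ring re-aromatise after each methylation; no stereocentre is formed.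

**Step 2**
Reactants: 2 1-(2,4,6-trihydroxy-3,5-dimethylphenyl)ethanone
Product: 3 1-(2,6-dihydroxy-4-methoxy-3,5-dimethylphenyl)ethanone
Conditions: Me2SO4 (1.0 equiv), K2CO3, acetone, rt
Reagents that add atoms: dimethyl sulfate COS(=O)(=O)OC
Why: Williamson O-methylation that should select the 4-OH para to the acetyl group, the most acidic one and the only one not held in a hydrogen bond to the ketone.

**Step 3**
Reactants: 3 1-(2,6-dihydroxy-4-methoxy-3,5-dimethylphenyl)ethanone
Product: 4 5-methoxy-4,6-dimethylbenzene-1,3-diol
Conditions: 85% H3PO4, 120 °C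
Reagents that add atoms: none
Why: Acid-mediated protodeacylation (retro-Friedel–Crafts), made easy by ipso protonation of the ring carbon flanked by two hydroxyl groups and loss of the acylium ion as acetic acid.

**Step 4**
Reactants: 4 5-methoxy-4,6-dimethylbenzene-1,3-diol; 5 (E)-4-methylpent-2-enal
Product: 7 2-[(3R)-1-hydroxy-4-methylpentan-3-yl]-5-methoxy-4,6-dimethylbenzene-1,3-diol, via chromanol lactol 6 (not isolated)
Conditions: (R)-α,α-diphenylprolinol TMS ether (20 mol %), PhCO2H (20 mol %), CHCl3, 0 °C to rt; then NaBH4, MeOH, 0 °C
Reagents that add atoms: none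
Why: Iminium-catalysed Friedel–Crafts-type conjugate addition of the only free ring carbon of 4 to the enal, then lactol closure and borohydride reduction; the diphenyl(silyloxy)methyl group of the (R)-catalyst covers one face of the s-trans E-iminium ion, so the arene adds to the open face, which for this substituent pattern gives the (R)-centre.

**Step 5**
Reactants: 7 2-[(3R)-1-hydroxy-4-methylpentan-3-yl]-5-methoxy-4,6-dimethylbenzene-1,3-diol
Product: 8 tris(tert-butyldimethylsilyl) ether of 7
Conditions: TBSOTf (3.6 equiv), 2,6-lutidine, CH2Cl2, 0 °C to rt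
Reagents that add atoms: tert-butyldimethylsilyl triflate CC(C)(C)[Si](C)(C)OS(=O)(=O)C(F)(F)F
Why: Exhaustive O-silylation with the triflate, which also reaches the two hindered phenols and masks all acidic protons before the organometallic step; the stereocentre is untouched.

**Step 6**
Reactants: 8 tris(tert-butyldimethylsilyl) ether of 7
Product: 9 (R)-configured primary bromide with both aryl silyl ethers intact
Conditions: Ph3PBr2 (1.2 equiv), CH2Cl2, 0 °C to rt
Reagents that add atoms: dibromotriphenylphosphorane BrP(Br)(c1ccccc1)(c1ccccc1)c1ccccc1
Why: Appel-type direct conversion of a primary alkyl silyl ether into the bromide through an oxyphosphonium ion (SN2 at CH2), a pathway closed to aryl silyl ethers.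

**Step 7**
Reactants: 10 (1R,5R)-β-pinene
Product: 12 (1S,5R)-nopinone, via ozonide 11 (not isolated)
Conditions: O3, CH2Cl2, −78 °C; then Me2S, −78 °C to rt
Reagents that add atoms: ozone [O-][O+]=O
Why: Ozonolysis of the exocyclic alkene ([3+2] cycloaddition, cycloreversion and recombination to the ozonide, then reductive cleavage) leaves both bridgehead stereocentres untouched.

**Step 8**
Reactants: 12 (1S,5R)-nopinone
Product: 13 (1S,5S)-apoverbenone
Conditions: IBX (2.5 equiv), toluene/DMSO 2:1, 70 °C
Reagents that add atoms: none
Why: IBX α,β-dehydrogenation of the ketone, which can only introduce the C3–C4 double bond because the other α-carbon is a bridgehead.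

**Step 9**
Reactants: 9 (R)-configured primary bromide; 13 (1S,5S)-apoverbenone
Product: 16 methyl (1S,2S,5S)-2-[(3R)-3-aryl-4-methylpentyl]-6,6-dimethylbicyclo[3.1.1]hept-3-en-2-yl carbonate (aryl = 2,6-bis(TBSO)-4-methoxy-3,5-dimethylphenyl), via Grignard reagent 14 (not isolated), via bromomagnesium alkoxide 15 (not isolated)
Conditions: Mg, THF, 40 °C; LaCl3·2LiCl, 13, −78 °C; then ClCO2Me, −78 to 0 °C
Reagents that add atoms: methyl chloroformate COC(Cl)=O
Why: Grignard 1,2-addition to the non-enolisable enone, with the lanthanum salt suppressing conjugate addition, takes place on the carbonyl face anti to the gem-dimethyl bridge, so the new tertiary centre carries the chain anti and the oxygen syn to that bridge, and the alkoxide is acylated in the same flask.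

**Step 10**
Reactants: 16 methyl (1S,2S,5S)-2-[(3R)-3-aryl-4-methylpentyl]-6,6-dimethylbicyclo[3.1.1]hept-3-en-2-yl carbonate
Product: 18 spiro-annulated hydroxy-dienone (vinylogous acid) with the pin-3-ene C2 as second spiro carbon, via bisphenol carbonate 17 (not isolated)
Conditions: TBAF (2.1 equiv), THF, 0 °C; then Pd2(dba)3 (2.5 mol %), PPh3 (12 mol %), THF, rt to 45 °C; aq. HCl work-up
Reagents that add atoms: none
Why: Fluoride first frees the two phenols (17); Pd(0) then ionises the tertiary allylic carbonate with inversion, so palladium sits on the open face of the pinene π-allyl unit (C2–C3–C4), anti to the gem-dimethyl bridge, while CO2 and methoxide are released. The phenoxide attacks through its ipso carbon (the ring carbon between the two oxygens) at the substituted allyl terminus C2 in an outer-sphere step anti to palladium, a 5-exo closure through the three-carbon tether (attack at C4 would need a bridged seven-membered ring). The closest known reaction type is the Pd-catalysed intramolecular ipso-Friedel–Crafts (dearomative Tsuji–Trost) allylic alkylation of phenols to spiro[4.5]cyclohexadienones, together with the Pd-mediated alkylative dearomatisation of phloroglucinols. The new quaternary stereocentre at pinane C2 is fixed by the double inversion (net retention): the ring carbon takes the place of the carbonate oxygen, syn to the gem-dimethyl bridge, the face a direct attack on the pinene would avoid; the CH(iPr) centre is untouched and the spiro carbon of the six-membered ring is not yet stereogenic because the two enol tautomers of 18 interconvert. The step needs C- over O-allylation and closure rather than β-hydride elimination; O-allyl ethers re-ionise under Pd(0), whereas 18 is a vinylogous acid (pKa about 5) held as its delocalised anion, which should make the carbocycle the thermodynamic sink.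

**Step 11**
Reactants: 18 spiro-annulated hydroxy-dienone
Product: 19 C-methylated spiro trione monoenol ether, still with the pinene ring alkene
Conditions: NaOMe (1.1 equiv), MeI (3 equiv), MeOH, 0 °C to rt
Reagents that add atoms: iodomethane CI
Why: C-alkylation of the delocalised vinylogous-acid anion (the classical C-methylation of dearomatised phloroglucinols, self-limiting because no enolisable position remains) makes the spiro carbon a stereocentre by choice between the two diastereotopic enolate carbons: methyl iodide comes from the ring face turned away from the pinane, and of the two carbons on that face the one under the isopropyl group is screened while the one on the flank syn to the C–H of the CH(iPr) carbon is open, which puts the gem-dimethyl carbonyl flank cis to that hydrogen as in the target.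

**Step 12**
Reactants: 19 C-methylated spiro trione monoenol ether
Product: 20 target compound CNP0307059.1
Conditions: H2 (1 atm), 5% Pd/C, EtOAc, rt
Reagents that add atoms: none
Why: Heterogeneous hydrogenation of the cis-disubstituted ring alkene from the face anti to the gem-dimethyl bridge creates no stereocentre, and the tetrasubstituted β-methoxy enone and the ketones should be inert under these conditions.

**Compound list**

1 | 1-(2,4,6-trihydroxyphenyl)ethanone | CC(=O)c1c(O)cc(O)cc1O | starting material
2 | 1-(2,4,6-trihydroxy-3,5-dimethylphenyl)ethanone | CC(=O)c1c(O)c(C)c(O)c(C)c1O | intermediate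
3 | 1-(2,6-dihydroxy-4-methoxy-3,5-dimethylphenyl)ethanone | COc1c(C)c(O)c(C(C)=O)c(O)c1C | intermediate
4 | 5-methoxy-4,6-dimethylbenzene-1,3-diol | COc1c(C)c(O)cc(O)c1C | intermediate
5 | (E)-4-methylpent-2-enal | CC(C)/C=C/C=O | starting material
6 | (4R)-7-methoxy-6,8-dimethyl-4-(propan-2-yl)chromane-2,5-diol (lactol, both anomers) | COc1c(C)c(O)c2c(c1C)OC(O)C[C@@H]2C(C)C | intermediate (not isolated)
7 | 2-[(3R)-1-hydroxy-4-methylpentan-3-yl]-5-methoxy-4,6-dimethylbenzene-1,3-diol | COc1c(C)c(O)c([C@@H](C(C)C)CCO)c(O)c1C | intermediate
8 | tris(tert-butyldimethylsilyl) ether of 7 (both phenols and the primary alcohol silylated, 3R) | COc1c(C)c(O[Si](C)(C)C(C)(C)C)c([C@@H](C(C)C)CCO[Si](C)(C)C(C)(C)C)c(O[Si](C)(C)C(C)(C)C)c1C | intermediate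
9 | 2-[(3R)-1-bromo-4-methylpentan-3-yl]-5-methoxy-4,6-dimethyl-1,3-phenylene bis(tert-butyldimethylsilyl) ether | COc1c(C)c(O[Si](C)(C)C(C)(C)C)c([C@@H](C(C)C)CCBr)c(O[Si](C)(C)C(C)(C)C)c1C | intermediate
10 | (1R,5R)-6,6-dimethyl-2-methylidenebicyclo[3.1.1]heptane, (+)-β-pinene | C=C1CC[C@@H]2C[C@H]1C2(C)C | starting material
11 | spiro-1,2,4-trioxolane (ozonide) of 10, bridgeheads as in 10 | C1OC2(OO1)CC[C@@H]3C[C@H]2C3(C)C | intermediate (not isolated)
12 | (1S,5R)-6,6-dimethylbicyclo[3.1.1]heptan-2-one, nopinone | O=C1CC[C@@H]2C[C@H]1C2(C)C | intermediate
13 | (1S,5S)-6,6-dimethylbicyclo[3.1.1]hept-3-en-2-one, apoverbenone | O=C1C=C[C@@H]2C[C@H]1C2(C)C | intermediate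
14 | Grignard reagent of 9 (bromomagnesium on the primary carbon, 3R) | COc1c(C)c(O[Si](C)(C)C(C)(C)C)c([C@@H](C(C)C)CC[Mg]Br)c(O[Si](C)(C)C(C)(C)C)c1C | intermediate (not isolated)
15 | bromomagnesium alkoxide of the tertiary allylic alcohol (chain anti, oxygen syn to the gem-dimethyl bridge) | COc1c(C)c(O[Si](C)(C)C(C)(C)C)c([C@@H](C(C)C)CC[C@]2(O[Mg]Br)C=C[C@@H]3C[C@H]2C3(C)C)c(O[Si](C)(C)C(C)(C)C)c1C | intermediate (not isolated)
16 | methyl (1S,2S,5S)-2-{(3R)-3-[2,6-bis(tert-butyldimethylsilyloxy)-4-methoxy-3,5-dimethylphenyl]-4-methylpentyl}-6,6-dimethylbicyclo[3.1.1]hept-3-en-2-yl carbonate | COc1c(C)c(O[Si](C)(C)C(C)(C)C)c([C@@H](C(C)C)CC[C@]2(OC(=O)OC)C=C[C@@H]3C[C@H]2C3(C)C)c(O[Si](C)(C)C(C)(C)C)c1C | intermediate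
17 | bis-phenol corresponding to 16 (both silyl groups removed, as its bis-phenoxide in the flask) | COc1c(C)c(O)c([C@@H](C(C)C)CC[C@]2(OC(=O)OC)C=C[C@@H]3C[C@H]2C3(C)C)c(O)c1C | intermediate (not isolated)
18 | dispiro compound: 5-hydroxy-3-methoxy-2,4-dimethylcyclohexa-2,4-dien-1-one whose C6 is spiro-fused to a cyclopentane carrying (R)-CH(iPr) next to C6 and, on the other side, spiro C2 of the 6,6-dimethylbicyclo[3.1.1]hept-3-ene; at pinene C2 the dienone carbon is syn and the ring CH2 anti to the gem-dimethyl bridge | COC1=C(C)C(=O)C2(C(O)=C1C)[C@@H](C(C)C)CC[C@@]21C=C[C@@H]2C[C@H]1C2(C)C | intermediate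
19 | 3,4-didehydro analogue of the target (pinene C3=C4 double bond); on the cyclopentane the C(=O)CMe2 carbonyl is cis to the H of CH(iPr) and the enone carbonyl is cis to isopropyl | COC1=C(C)C(=O)[C@@]2(C(=O)C1(C)C)[C@@H](C(C)C)CC[C@@]21C=C[C@@H]2C[C@H]1C2(C)C | intermediate
20 | CNP0307059.1 | COC1=C(C)C(=O)[C@@]2(C(=O)C1(C)C)[C@@H](C(C)C)CC[C@@]21CC[C@@H]2C[C@H]1C2(C)C | target

**Total step count:** 12. **Longest linear sequence:** 10 (steps 1–6 and 9–12).

**Steps most likely to fail**

Step 10. After ionisation the arene carbon has to reach the allyl terminus on the face under the gem-dimethyl bridge. If this closure is slow, O-allylation to a seven-membered aryl ether, re-ionisation of the dearomatised product with rearomatisation, or β-hydride elimination from the π-allyl complex can take over. The fallback sets out from 16. It is desilylated (TBAF) to 17 and C-methylated before ring closure (KOtBu, MeI, t-BuOH/THF); alkylation at one of the two equivalent methyl-bearing ring carbons dearomatises the ring and gives the β-triketone carbonate F1, in which the future spiro carbon is still a CH. Pd(PPh3)4 in THF then closes the ring as an ordinary Tsuji–Trost alkylation of a 2-substituted cyclic 1,3-dione. This soft carbon nucleophile cannot revert by rearomatisation, and its O-allyl isomers re-ionise. The same double inversion fixes pinane C2, but the spiro carbon of the six-membered ring is now set in the closure itself, with the two epimers equilibrating through reversible ionisation and being separated. The fallback comes back to the route at 19.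

Step 11. The discrimination between the two diastereotopic enolate carbons may be poor or inverted, because the methyl group already on the reacting carbon is pushed toward the pinane gem-dimethyl bridge; O-methylation may also compete. The fallback sets out from 16 and differentiates the two flanks before the ring is closed. Only one silyl ether is removed (TBAF, 1.0 equiv; the two aryl silyl ethers are equivalent) to give the mono-silylated monophenol carbonate F2. Pd(0) cyclisation through the ring carbon next to the free phenoxide gives the spiro silyl dienol ether F3, with a ketone on one flank and a silyl dienol ether on the other. Allylic 1,3-strain should make the C–H of the CH(iPr) carbon eclipse the bulky silyloxy-bearing flank, which places that flank cis to this hydrogen, as the later C(=O)CMe2 unit requires. Diimide (potassium azodicarboxylate, AcOH) saturates the ring alkene to the dihydro silyl dienol ether F4. Simmons–Smith cyclopropanation of the silyl enol ether (Et2Zn, CH2I2) gives the siloxycyclopropane F5. Fluoride-induced opening of the cyclopropanol (TBAF, then water) turns the ring CH2 into the second methyl group and arrives at 20 without passing through the symmetric enolate.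

Step 4. The β-isopropyl iminium ion and a nucleophilic carbon flanked by two hydroxyl groups may make the conjugate addition slow, so that an acid-catalysed racemic background reaction erodes the enantiomeric purity. The fallback sets out from 4. Pechmann condensation with ethyl 4-methyl-3-oxopentanoate (TFA or H2SO4) gives the 4-isopropylcoumarin F6 as a single regioisomer. Copper hydride conjugate reduction with a chiral bisphosphine (Cu(OAc)2, DTBM-SEGPHOS enantiomer chosen for the (R)-product, PMHS, t-BuOH) sets the benzylic stereocentre in the dihydrocoumarin F7. LiAlH4 opens the lactone and rejoins the route at 7.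

**Further compounds**

F1 | step 10 | methyl (1S,2S,5S)-2-[(3R)-3-(4-methoxy-3,5,5-trimethyl-2,6-dioxocyclohex-3-en-1-yl)-4-methylpentyl]-6,6-dimethylbicyclo[3.1.1]hept-3-en-2-yl carbonate | COC1=C(C)C(=O)C(C(=O)C1(C)C)[C@@H](C(C)C)CC[C@]2(OC(=O)OC)C=C[C@@H]3C[C@H]2C3(C)C
F2 | step 11 | mono-desilylated 16 (one free phenol, one TBS ether) | COc1c(C)c(O)c([C@@H](C(C)C)CC[C@]2(OC(=O)OC)C=C[C@@H]3C[C@H]2C3(C)C)c(O[Si](C)(C)C(C)(C)C)c1C
F3 | step 11 | spiro 5-(tert-butyldimethylsilyloxy)-3-methoxy-2,4-dimethylcyclohexa-2,4-dienone with the pin-3-ene unit, silyloxy flank cis to the H of CH(iPr) | COC1=C(C)C(=O)[C@@]2(C(O[Si](C)(C)C(C)(C)C)=C1C)[C@@H](C(C)C)CC[C@@]21C=C[C@@H]2C[C@H]1C2(C)C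
F4 | step 11 | dihydro-F3 (pinane ring saturated) | COC1=C(C)C(=O)[C@@]2(C(O[Si](C)(C)C(C)(C)C)=C1C)[C@@H](C(C)C)CC[C@@]21CC[C@@H]2C[C@H]1C2(C)C
F5 | step 11 | siloxycyclopropane from F4 (CH2 bridging the silyloxy carbon and the adjacent methyl-bearing carbon) | COC1=C(C)C(=O)[C@@]2(C3(O[Si](C)(C)C(C)(C)C)CC13C)[C@@H](C(C)C)CC[C@@]21CC[C@@H]2C[C@H]1C2(C)C
F6 | step 4 | 5-hydroxy-7-methoxy-6,8-dimethyl-4-(propan-2-yl)-2H-chromen-2-one | COc1c(C)c(O)c2c(c1C)OC(=O)C=C2C(C)C
F7 | step 4 | (4R)-5-hydroxy-7-methoxy-6,8-dimethyl-4-(propan-2-yl)chroman-2-one | COc1c(C)c(O)c2c(c1C)OC(=O)C[C@@H]2C(C)C
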